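**Plan**

1. Retrosynthesis: cut both C11–C15′ bonds of the 12-membered ring (this leaves one monomer, a C15 allylic bromide carrying a C11–H propanoate), then C7–C11, then C3–C4 (ring A), then C4–C15 and C5=C4, then the cyclopropane CH2 and the C10–vinyl bond, back to 2-methylcyclohexane-1,3-dione.
2. Enabling feature (each half numbered as a lindenane: cyclopropane C1–C2–C3; ring A C1, C3, C4, C5, C10; ring B C5–C10; C14 on C10; C15 on C4; C11 on C7): without the C3–C4 bond, C1–C2–C3 is an unsubstituted cyclopropyl group on quaternary C10 with two diastereotopic CH2 groups, and C4 is the bromine-bearing carbon of an exocyclic C4=C5 alkene on ring B whose geometry points the C–Br bond at that cyclopropyl group.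
3. Forward: ring B is the purchased ring; the cyclopropane is made on the achiral dione (steps 1–3); ring A closes in step 8; ring B is then oxidised to the 4,6-dien-8-one (steps 9–16); the 12-membered ring closes last by head-to-tail double C-alkylation (step 21).
4. Ring B stays saturated through step 8, because C8 can only be oxidised from a C9 ketone and the C9 carbinol is set reliably only on the rigid tricycle; the provisional C9 silyl ether meanwhile steers the C–H step.
5. Stereochemistry: C10 from CBS desymmetrisation (step 4); C1 and C3 from the choice between the two cyclopropyl CH2 groups (step 8, substrate plus ligand); C9 from hydride delivery anti to the C10 methyl (step 12); both C11 centres from enolate alkylation on the α face during cyclodimerisation (step 21).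
6. Convention: β is the ring face that carries the C10 methyl group (C14); α is the opposite face.

Key step: step 8

Assumption (step 4): hydride is taken to add to the carbonyl face syn to the methyl group, as for 2-allyl-2-methylcyclohexane-1,3-dione, so the carbinol is cis to cyclopropyl; this centre is erased in step 10, and a reversed preference would be met with the enantiomeric catalyst, which gives the same C10 configuration with the epimeric, equally usable carbinol.

Remark: potassium {[(4-methoxybenzyl)oxy]methyl}trifluoroborate (11) is taken as purchased; it is otherwise made in one operation from potassium (bromomethyl)trifluoroborate and sodium 4-methoxybenzyl oxide.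

**Route**

Step 1
Reactants: 1 2-methylcyclohexane-1,3-dione; 2 1-[(trimethylsilyl)ethynyl]-1,2-benziodoxol-3(1H)-one (TMS-EBX)
Product: 3 2-ethynyl-2-methylcyclohexane-1,3-dione
Conditions: Bu4NF, THF, −78 °C to rt
Reagents that add atoms: none
Why: Fluoride unmasks the ethynylbenziodoxolone and forms the dione enolate, whose C-alkynylation by the hypervalent iodine reagent (electrophilic alkynylation) builds the quaternary carbon that becomes C10.

Step 2
Reactants: 3 2-ethynyl-2-methylcyclohexane-1,3-dione
Product: 4 2-ethenyl-2-methylcyclohexane-1,3-dione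
Conditions: H2 (1 atm), Pd/CaCO3 poisoned with Pb(OAc)2, quinoline, EtOAc, rt
Reagents that add atoms: none
Why: Semi-hydrogenation over the poisoned palladium catalyst (Lindlar reduction) should stop at the alkene and leave the non-enolisable diketone untouched.

Step 3
Reactants: 4 2-ethenyl-2-methylcyclohexane-1,3-dione; 5 diiodomethane
Product: 6 2-cyclopropyl-2-methylcyclohexane-1,3-dione
Conditions: Et2Zn, CF3CO2H, CH2Cl2, 0 °C to rt
Reagents that add atoms: none
Why: CF3CO2ZnCH2I (Simmons–Smith cyclopropanation, Shi variant) is electrophilic enough for a monosubstituted alkene flanked by two carbonyl groups, and the product is achiral, so no stereocontrol is needed.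

Step 4
Reactants: 6 2-cyclopropyl-2-methylcyclohexane-1,3-dione
Product: 7 (2R,3R)-2-cyclopropyl-3-hydroxy-2-methylcyclohexan-1-one (hydroxyl cis to cyclopropyl; C3 is C9, C2 is C10, C1 is C5)
Conditions: (S)-Me-CBS oxazaborolidine (20 mol %), BH3·SMe2 (0.6 equiv), THF, −30 °C; MeOH quench
Reagents that add atoms: none
Why: Corey–Bakshi–Shibata reduction differentiates the enantiotopic carbonyl groups (large flank is quaternary C10, hydride syn to the methyl group), which sets C10 and a provisional C9; the minor diastereomer, which would carry the opposite C10, is removed by chromatography.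

Step 5
Reactants: 7 (2R,3R)-2-cyclopropyl-3-hydroxy-2-methylcyclohexan-1-one
Product: 8 (2R,3R)-3-(tert-butyldimethylsilyloxy)-2-cyclopropyl-2-methylcyclohexan-1-one
Conditions: TBSOTf, 2,6-lutidine, CH2Cl2, −78 to 0 °C
Reagents that add atoms: tert-butyldimethylsilyl trifluoromethanesulfonate, CC(C)(C)[Si](C)(C)OS(=O)(=O)C(F)(F)F
Why: A silyl triflate with a hindered pyridine base silylates the neopentyl secondary alcohol without retro-aldol cleavage of the β-hydroxy ketone (silyl ether formation).

Step 6
Reactants: 8 (2R,3R)-3-(tert-butyldimethylsilyloxy)-2-cyclopropyl-2-methylcyclohexan-1-one; 9 carbon tetrabromide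
Product: 10 1,1-dibromoalkene (8 with C5=O replaced by C5=CBr2; 9α-OTBS cis to cyclopropyl)
Conditions: CBr4, PPh3, Zn dust, CH2Cl2, rt, 24 h; then 8, toluene, 100 °C
Reagents that add atoms: none
Why: The preformed ylide Ph3P=CBr2 (Ramirez dibromo-olefination, first stage of the Corey–Fuchs sequence) converts the only carbonyl group into the 1,1-dibromoalkene, and the zinc variant avoids Ph3PBr2, which would attack the silyl ether.

Step 7
Reactants: 10 1,1-dibromoalkene; 11 potassium {[(4-methoxybenzyl)oxy]methyl}trifluoroborate
Product: 12 (Z)-alkenyl bromide with exocyclic C5=C4(Br)CH2OPMB (bromine cis to C10, C15 cis to C6, 9α-OTBS)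
Conditions: Pd(OAc)2 (5 mol %), RuPhos (10 mol %), Cs2CO3, toluene/H2O (10:1), 80 °C
Reagents that add atoms: none
Why: Oxidative addition occurs at the C–Br bond cis to the C6 methylene and far from quaternary C10, so stereoselective Suzuki–Miyaura mono-coupling of the 1,1-dibromoalkene places C15 cis to C6 and leaves the hindered bromine cis to C10.

Step 8
Reactants: 12 (Z)-alkenyl bromide
Product: 13 tricyclic ether (rings A and B with the C1–C2–C3 cyclopropane, C4=C5, 15-OPMB, 9α-OTBS; H1 and H3 α, C2 and C14 β)
Conditions: Pd(OAc)2 (5 mol %), (R,R)-TADDOL-derived N,N-dimethylphosphoramidite (10 mol %; the enantiomer matched to the substrate is used), PivOH (30 mol %), Cs2CO3 (1.5 equiv), mesitylene, 110 °C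
Reagents that add atoms: none
Why: Zerovalent palladium, formed from Pd(OAc)2 and the phosphoramidite, inserts into the C4–Br bond, which the alkene geometry holds next to the cyclopropyl group on C10; pivalate-assisted concerted metalation–deprotonation of a cyclopropyl C–H bond cis to C10 then gives a six-membered palladacycle (Pd, C4, C5, C10, C1, C3) and reductive elimination forms C3–C4. The closest known reaction type is the intramolecular palladium-catalysed C(sp3)–H arylation and alkenylation of cyclopropanes, including its enantioselective form with TADDOL-derived phosphoramidites, in which the ligand chooses between two methylene groups. Ring A closes as a five-membered ring by C(sp2)–C(sp3) reductive elimination from the six-membered palladacycle, and its fusion to the cyclopropane can only be cis. C1 and C3 are set together by the choice between the two diastereotopic methylene groups: the one that is metalated becomes C3, the other C2. The step needs C2 on the β face; in the reactive chair the cyclopropyl group is equatorial and the C9 silyl ether axial on the α face, so the transition state that turns the spectator methylene to the α face collides with the silyloxy group while the desired one meets only the methyl group, and the ligand enantiomer is chosen to reinforce this bias. Cyclopropane C–H bonds are acidic enough for this manifold and the alkenylpalladium intermediate has no accessible β-hydrogen, so protodebromination is the main competitor, to be suppressed by dry carbonate and the pivalate shuttle.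

Step 9
Reactants: 13 tricyclic ether
Product: 14 tricyclic 9α-alcohol (15-OPMB)
Conditions: Bu4NF, THF, 40 °C
Reagents that add atoms: none
Why: Fluoride cleaves the only silyl ether while the 4-methoxybenzyl ether is inert (desilylation).

Step 10
Reactants: 14 tricyclic 9α-alcohol
Product: 15 tricyclic 9-ketone (15-OPMB)
Conditions: Dess–Martin periodinane, NaHCO3, CH2Cl2, 0 °C to rt
Reagents that add atoms: none
Why: Buffered Dess–Martin oxidation gives the ketone and erases the provisional C9 centre without touching the tetrasubstituted alkene or the cyclopropane.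

Step 11
Reactants: 15 tricyclic 9-ketone
Product: 17 tricyclic 7-en-9-one, via trimethylsilyl enol ether 16 (not isolated)
Conditions: LiN(SiMe3)2, Me3SiCl, THF, −78 °C; then Pd(OAc)2 (1.1 equiv), MeCN, rt
Reagents that add atoms: none
Why: C8 is the only enolisable position, so silyl enol ether formation followed by dehydrosilylation with palladium diacetate (Saegusa–Ito oxidation) introduces the C7=C8 double bond.

Step 12
Reactants: 17 tricyclic 7-en-9-one
Product: 18 tricyclic 7-en-9β-ol
Conditions: NaBH4, CeCl3·7H2O, MeOH, −78 °C
Reagents that add atoms: none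
Why: In this Luche 1,2-reduction hydride should add to C9 from the α face, anti to the axial C10 methyl group, so the carbinol is β and cis to the methyl group as in the target.

Step 13
Reactants: 18 tricyclic 7-en-9β-ol
Product: 19 7β,8β-epoxy-9β-ol
Conditions: VO(acac)2 (5 mol %), tBuOOH, CH2Cl2, 0 °C
Reagents that add atoms: tert-butyl hydroperoxide, CC(C)(C)OO
Why: VO(acac)2-catalysed hydroxyl-directed epoxidation delivers oxygen to the allylic C7=C8 bond syn to the C9 hydroxyl and spares the remote tetrasubstituted C4=C5 bond.

Step 14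
Reactants: 19 7β,8β-epoxy-9β-ol
Product: 20 7β,8β-epoxy 9β-silyl ether
Conditions: TBSOTf, 2,6-lutidine, CH2Cl2, −78 °C
Reagents that add atoms: tert-butyldimethylsilyl trifluoromethanesulfonate, CC(C)(C)[Si](C)(C)OS(=O)(=O)C(F)(F)F
Why: Buffered silyl triflate at low temperature should protect the hindered C9 alcohol faster than it opens the epoxide (silyl ether formation).

Step 15
Reactants: 20 7β,8β-epoxy 9β-silyl ether
Product: 23 4,6-dien-8β-ol (9β-OTBS, 15-OPMB), via hydroxy selenide 21 (not isolated), via selenoxide 22 (not isolated)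
Conditions: (PhSe)2, NaBH4, EtOH, 60 °C; then H2O2 (30 %), pyridine, THF, 0 °C to rt
Reagents that add atoms: none
Why: PhSeNa opens the epoxide at C7, the carbon remote from the silyloxy group, and the derived selenoxide eliminates syn, away from the carbinol and towards the allylic C6 hydrogen, to give the conjugated dienol (Sharpless epoxide-to-allylic-alcohol transposition).

Step 16
Reactants: 23 4,6-dien-8β-ol
Product: 24 tricyclic dienone monomer (4,6-dien-8-one, 9β-OTBS, 15-OPMB)
Conditions: Dess–Martin periodinane, NaHCO3, CH2Cl2, 0 °C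
Reagents that add atoms: none
Why: Dess–Martin oxidation of the dienylic C8 alcohol gives the linear dienone, so the C8 carbinol configuration is irrelevant.

Step 17
Reactants: 24 tricyclic dienone monomer
Product: 25 7-iodo dienone
Conditions: I2, pyridine, CH2Cl2, rt
Reagents that add atoms: iodine, II
Why: Pyridine adds reversibly to C6, the resulting enolate is iodinated at C7 and pyridine is expelled (Johnson α-iodination of enones, an addition–elimination of the Baylis–Hillman type).

Step 18
Reactants: 25 7-iodo dienone; 26 methyl 2-bromopropanoate (racemic)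
Product: 27 propanoate monomer (25 with iodine replaced by CH(CH3)CO2Me; C11 epimers)
Conditions: 26, Zn dust (Me3SiCl-activated), THF, rt; then 25, Pd2(dba)3 (2.5 mol %), XPhos (10 mol %), THF, rt to 40 °C
Reagents that add atoms: none
Why: The α-iodoenone adds rapidly to zerovalent palladium and transmetalation with BrZnCH(CH3)CO2Me followed by reductive elimination (Negishi-type coupling of a Reformatsky reagent) joins C11 to C7, the C11 mixture being inconsequential because this centre is deprotonated in step 21.

Step 19
Reactants: 27 propanoate monomer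
Product: 28 C15 allylic alcohol
Conditions: DDQ, CH2Cl2/pH 7 buffer (10:1), 0 °C
Reagents that add atoms: none
Why: DDQ oxidises the electron-rich 4-methoxybenzyl ether to an oxocarbenium ion that water hydrolyses, leaving the silyl ether and the electron-poor dienone untouched (oxidative debenzylation).

Step 20
Reactants: 28 C15 allylic alcohol; 9 carbon tetrabromide
Product: 29 C15 allylic bromide
Conditions: CBr4, PPh3, CH2Cl2, 0 °C
Reagents that add atoms: none
Why: Appel bromination converts the primary allylic alcohol under neutral conditions, with no base present to trigger premature self-alkylation.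

Step 21
Reactants: 29 C15 allylic bromide (two molecules)
Product: 31 bis(silyl) macrocycle (9,9′-di-OTBS cycloshizukaol A), via linear dimer bromide 30 (not isolated)
Conditions: Cs2CO3 (5 equiv), DMF, 40 °C, syringe-pump addition of 29 (final 2 mM)
Reagents that add atoms: none
Why: The C11 proton, α to the ester and allylic to the dienone, is the most acidic C–H, and its dienolate formed with Cs2CO3 should C-alkylate the allylic bromide of a second molecule and then close the 12-membered ring by a second, intramolecular SN2 under high dilution (double enolate alkylation, cyclodimerisation); each C11 is expected to be set by attack of C15 on the enolate face anti to the β-oriented C10 methyl and C9 silyloxy groups, the C2-symmetric ring being the diastereomer in which the two dienone plates meet through their unhindered α faces.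

Step 22
Reactants: 31 bis(silyl) macrocycle
Product: 32 cycloshizukaol A
Conditions: HF·pyridine, pyridine, THF, 0 °C to rt
Reagents that add atoms: none
Why: Buffered hydrogen fluoride cleaves the two hindered α-keto silyl ethers without the basic conditions that would isomerise the α-ketols (desilylation).

**Compound list**

1 | 2-methylcyclohexane-1,3-dione | CC1C(=O)CCCC1=O | starting material
2 | 1-[(trimethylsilyl)ethynyl]-1,2-benziodoxol-3(1H)-one | C[Si](C)(C)C#CI1OC(=O)c2ccccc12 | starting material
3 | 2-ethynyl-2-methylcyclohexane-1,3-dione | C#CC1(C)C(=O)CCCC1=O | intermediate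
4 | 2-ethenyl-2-methylcyclohexane-1,3-dione | C=CC1(C)C(=O)CCCC1=O | intermediate
5 | diiodomethane | ICI | starting material
6 | 2-cyclopropyl-2-methylcyclohexane-1,3-dione | CC1(C2CC2)C(=O)CCCC1=O | intermediate
7 | (2R,3R)-2-cyclopropyl-3-hydroxy-2-methylcyclohexan-1-one | O=C1CCC[C@@H](O)[C@@]1(C)C1CC1 | intermediate
8 | (2R,3R)-3-(tert-butyldimethylsilyloxy)-2-cyclopropyl-2-methylcyclohexan-1-one | O=C1CCC[C@@H](O[Si](C)(C)C(C)(C)C)[C@@]1(C)C1CC1 | intermediate
9 | carbon tetrabromide | BrC(Br)(Br)Br | starting material
10 | 1,1-dibromoalkene (exocyclic C5=CBr2, 9α-OTBS) | BrC(Br)=C1CCC[C@@H](O[Si](C)(C)C(C)(C)C)[C@@]1(C)C1CC1 | intermediate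
11 | potassium {[(4-methoxybenzyl)oxy]methyl}trifluoroborate | COc1ccc(COC[B-](F)(F)F)cc1.[K+] | starting material
12 | (Z)-alkenyl bromide (C5=C4(Br)CH2OPMB, Br cis to C10, 9α-OTBS) | COc1ccc(COC/C(Br)=C2\CCC[C@@H](O[Si](C)(C)C(C)(C)C)[C@@]2(C)C2CC2)cc1 | intermediate
13 | tricyclic ether (15-OPMB, 9α-OTBS, C4=C5) | COc1ccc(COCC2=C3CCC[C@@H](O[Si](C)(C)C(C)(C)C)[C@@]3(C)[C@@H]3C[C@H]23)cc1 | intermediate
14 | tricyclic 9α-alcohol | COc1ccc(COCC2=C3CCC[C@@H](O)[C@@]3(C)[C@@H]3C[C@H]23)cc1 | intermediate
15 | tricyclic 9-ketone | COc1ccc(COCC2=C3CCCC(=O)[C@@]3(C)[C@@H]3C[C@H]23)cc1 | intermediate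
16 | trimethylsilyl enol ether (C8=C9–OSiMe3) | COc1ccc(COCC2=C3CCC=C(O[Si](C)(C)C)[C@@]3(C)[C@@H]3C[C@H]23)cc1 | intermediate (not isolated)
17 | tricyclic 7-en-9-one | COc1ccc(COCC2=C3CC=CC(=O)[C@@]3(C)[C@@H]3C[C@H]23)cc1 | intermediate
18 | tricyclic 7-en-9β-ol | COc1ccc(COCC2=C3CC=C[C@H](O)[C@@]3(C)[C@@H]3C[C@H]23)cc1 | intermediate
19 | 7β,8β-epoxy-9β-ol | COc1ccc(COCC2=C3C[C@@H]4O[C@@H]4[C@H](O)[C@@]3(C)[C@@H]3C[C@H]23)cc1 | intermediate
20 | 7β,8β-epoxy 9β-silyl ether | COc1ccc(COCC2=C3C[C@@H]4O[C@@H]4[C@H](O[Si](C)(C)C(C)(C)C)[C@@]3(C)[C@@H]3C[C@H]23)cc1 | intermediate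
21 | hydroxy selenide (7α-SePh, 8β-OH, 9β-OTBS) | COc1ccc(COCC2=C3C[C@@H]([Se]c4ccccc4)[C@H](O)[C@H](O[Si](C)(C)C(C)(C)C)[C@@]3(C)[C@@H]3C[C@H]23)cc1 | intermediate (not isolated)
22 | selenoxide of 21 (selenium centre unassigned) | COc1ccc(COCC2=C3C[C@@H]([Se](=O)c4ccccc4)[C@H](O)[C@H](O[Si](C)(C)C(C)(C)C)[C@@]3(C)[C@@H]3C[C@H]23)cc1 | intermediate (not isolated)
23 | 4,6-dien-8β-ol (9β-OTBS, 15-OPMB) | COc1ccc(COCC2=C3C=C[C@H](O)[C@H](O[Si](C)(C)C(C)(C)C)[C@@]3(C)[C@@H]3C[C@H]23)cc1 | intermediate
24 | tricyclic dienone monomer (4,6-dien-8-one, 9β-OTBS, 15-OPMB) | COc1ccc(COCC2=C3C=CC(=O)[C@H](O[Si](C)(C)C(C)(C)C)[C@@]3(C)[C@@H]3C[C@H]23)cc1 | intermediate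
25 | 7-iodo dienone | COc1ccc(COCC2=C3C=C(I)C(=O)[C@H](O[Si](C)(C)C(C)(C)C)[C@@]3(C)[C@@H]3C[C@H]23)cc1 | intermediate
26 | methyl 2-bromopropanoate (racemic) | COC(=O)C(C)Br | starting material
27 | propanoate monomer (C7–CH(CH3)CO2Me, C11 epimers, 15-OPMB) | COc1ccc(COCC2=C3C=C(C(C)C(=O)OC)C(=O)[C@H](O[Si](C)(C)C(C)(C)C)[C@@]3(C)[C@@H]3C[C@H]23)cc1 | intermediate
28 | C15 allylic alcohol (C11 epimers) | OCC1=C2C=C(C(C)C(=O)OC)C(=O)[C@H](O[Si](C)(C)C(C)(C)C)[C@@]2(C)[C@@H]2C[C@H]12 | intermediate
29 | C15 allylic bromide (C11 epimers) | BrCC1=C2C=C(C(C)C(=O)OC)C(=O)[C@H](O[Si](C)(C)C(C)(C)C)[C@@]2(C)[C@@H]2C[C@H]12 | intermediate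
30 | linear dimer bromide (first C11 quaternary, second C11 still C–H and unassigned) | BrCC1=C2C=C(C(=O)[C@H](O[Si](C)(C)C(C)(C)C)[C@@]2(C)[C@@H]2C[C@H]12)[C@](C)(C(=O)OC)CC1=C2C=C(C(C)C(=O)OC)C(=O)[C@H](O[Si](C)(C)C(C)(C)C)[C@@]2(C)[C@@H]2C[C@H]12 | intermediate (not isolated)
31 | bis(silyl) macrocycle (9,9′-di-OTBS cycloshizukaol A) | COC(=O)[C@]1(C)CC2=C3C=C(C(=O)[C@H](O[Si](C)(C)C(C)(C)C)[C@@]3(C)[C@@H]3C[C@H]23)[C@](C)(C(=O)OC)CC2=C3C=C1C(=O)[C@H](O[Si](C)(C)C(C)(C)C)[C@@]3(C)[C@@H]1C[C@H]21 | intermediate
32 | cycloshizukaol A | COC(=O)[C@]1(C)CC2=C3C=C(C(=O)[C@H](O)[C@@]3(C)[C@@H]3C[C@H]23)[C@](C)(C(=O)OC)CC2=C3C=C1C(=O)[C@H](O)[C@@]3(C)[C@@H]1C[C@H]21 | target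

**Step count and risks**

Total step count: 22. Longest linear sequence: 22 steps from 1 (the route is linear; step 21 joins two molecules of the same intermediate).

Steps most likely to fail:

1. Step 21. Chain growth may outrun ring closure, and the first, intermolecular alkylation may take place on the wrong enolate face (or at oxygen), so that the linear dimer cannot close to the C2-symmetric ring. The fallback is stepwise, sets out from 25 and 27 and comes back at 30. The 4-methoxybenzyl group of 25 is removed with DDQ to give the iodo alcohol F1, which is brominated (CBr4, PPh3) to the iodo bromide F2, an electrophile without a C11 proton. The enolate of 27, formed with LiN(SiMe3)2 in THF at −78 °C, is alkylated with F2 to the cross-coupled dimer F3, whose C11 epimers can be separated at this stage. Coupling with BrZnCH(CH3)CO2Me as in step 18 gives the diester F4, DDQ gives the dimer alcohol F5, and Appel bromination gives 30, now isolated and cyclised with Cs2CO3 in DMF under true high dilution to 31.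

2. Step 8. The hindered alkenylpalladium may be protodebrominated before it metalates the cyclopropane, or the wrong methylene may be metalated if substrate and ligand preferences oppose or the axial silyl ether crowds the palladacycle. The fallback moves absolute stereocontrol into the ring closure, sets out from 6 and comes back at 15. Dione 6 is mono-olefinated with Ph3P=CBr2 to the racemic dibromo ketone F6, which is coupled with 11 as in step 7 to the racemic bromo ketone F7. Ring closure of F7 under the conditions of step 8 is then a divergent reaction on a racemic mixture. The chiral catalyst metalates the methylene of the same absolute sense in both enantiomers, so one enantiomer gives 15 and the other the epimeric ketone F8, which is removed by chromatography. Steps 4, 5, 9 and 10 are then not needed, at the price of at most half of the material.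

3. Step 6. The α-quaternary ketone may be too hindered for the dibromomethylene ylide, so that no addition or only enolisation occurs. The fallback replaces the Wittig-type olefination by the copper-catalysed olefination of a hydrazone, sets out from 8 and comes back at 10. Ketone 8 is condensed with hydrazine hydrate (EtOH, AcOH cat., reflux) to the hydrazone F9, which is treated with CBr4 and CuCl (10 mol %) in DMSO with aqueous NH3 to give 10 with loss of nitrogen.

Further compounds
F1 | step 21 | iodo alcohol (25 with C15–OH) | OCC1=C2C=C(I)C(=O)[C@H](O[Si](C)(C)C(C)(C)C)[C@@]2(C)[C@@H]2C[C@H]12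
F2 | step 21 | iodo bromide (25 with C15–Br) | BrCC1=C2C=C(I)C(=O)[C@H](O[Si](C)(C)C(C)(C)C)[C@@]2(C)[C@@H]2C[C@H]12
F3 | step 21 | cross-coupled dimer (C11 of the 27 half bonded to C15 of the F2 half; 15-OPMB; C7′–I) | COc1ccc(COCC2=C3C=C(C(=O)[C@H](O[Si](C)(C)C(C)(C)C)[C@@]3(C)[C@@H]3C[C@H]23)[C@](C)(C(=O)OC)CC2=C3C=C(I)C(=O)[C@H](O[Si](C)(C)C(C)(C)C)[C@@]3(C)[C@@H]3C[C@H]23)cc1
F4 | step 21 | diester (F3 with iodine replaced by CH(CH3)CO2Me, that C11 unassigned) | COc1ccc(COCC2=C3C=C(C(=O)[C@H](O[Si](C)(C)C(C)(C)C)[C@@]3(C)[C@@H]3C[C@H]23)[C@](C)(C(=O)OC)CC2=C3C=C(C(C)C(=O)OC)C(=O)[C@H](O[Si](C)(C)C(C)(C)C)[C@@]3(C)[C@@H]3C[C@H]23)cc1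
F5 | step 21 | dimer alcohol (F4 with C15–OH) | OCC1=C2C=C(C(=O)[C@H](O[Si](C)(C)C(C)(C)C)[C@@]2(C)[C@@H]2C[C@H]12)[C@](C)(C(=O)OC)CC1=C2C=C(C(C)C(=O)OC)C(=O)[C@H](O[Si](C)(C)C(C)(C)C)[C@@]2(C)[C@@H]2C[C@H]12
F6 | step 8 | racemic dibromo ketone, 2-cyclopropyl-3-(dibromomethylidene)-2-methylcyclohexan-1-one | BrC(Br)=C1CCCC(=O)C1(C)C1CC1
F7 | step 8 | racemic bromo ketone (exocyclic C5=C4(Br)CH2OPMB, Br cis to C10, C9 ketone) | COc1ccc(COC/C(Br)=C2\CCCC(=O)C2(C)C2CC2)cc1
F8 | step 8 | epimeric ketone (diastereomer of 15 with C10 inverted, cyclopropane CH2 anti to the C10 methyl) | COc1ccc(COCC2=C3CCCC(=O)[C@]3(C)[C@@H]3C[C@H]23)cc1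
F9 | step 6 | hydrazone of 8 (C=N geometry unassigned) | NN=C1CCC[C@@H](O[Si](C)(C)C(C)(C)C)[C@@]1(C)C1CC1
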